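**Retrosynthetic overview**
1. The malonic half ester is put on last (Meldrum's acid) onto diterpenol 19. Its PMB ether 18 comes from aldehyde 16 (CHO to CH3), and 16 from cyclohexene 15 by reductive allylic transposition.
2. Feature used: in the 2,2-dimethyl-6-methylidenecyclohexyl ring the only stereocenter C1 sits between the CMe2 carbon C2 and the methylidene-bearing C6. With the C6=CH2 bond moved into the ring (C5=C6, exocyclic carbon as CH2OCO2Me) and one C2 methyl written as CHO, bonds C1–C2 and C3–C4 are those of an "ortho" Diels–Alder adduct of an (E)-1,2-disubstituted diene (C1, C6, C5, C4) with methacrolein (C2, C3).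
3. Key disconnection: catalytic enantioselective [4+2] cycloaddition of the linear tetraene carbonate 13 with methacrolein 14 to give 15. It forms the ring, the quaternary carbon and the stereocenter together.
4. Diene 13 comes from (2E,6E)-farnesol 1: terminal oxidative cleavage to the C12 aldehyde 7, dibromo-olefination, trans-selective vinylation, hydroxymethylation, carbonate formation.
5. Ring order: there is one carbocycle only; it is closed in step 8.

Key step: step 8

Assumption: the facial sense of the oxazaborolidinium catalyst is taken from its accepted model for 2-substituted acroleins (diene to the Re face of C2 with the (S)-catalyst); should the sense be the opposite, the equally available (R)-catalyst is used in step 8 and nothing else changes.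

**Route**

Step 1
Reactants: 1 (2E,6E)-farnesol
Product: 3 farnesyl 4-methoxybenzyl (PMB) ether, via sodium alkoxide 2 (not isolated)
Conditions: NaH, 4-methoxybenzyl chloride, n-Bu4NI (cat.), THF/DMF, 0 to 23 °C
Reagents that add atoms: sodium hydride [H-].[Na+] (sodium of 2 only); 4-methoxybenzyl chloride COc1ccc(CCl)cc1
Why: Williamson ether synthesis; the PMB ether should withstand base, organolithium, Lewis acid, palladium and hydrazine/KOH and is removable oxidatively at the end.

Step 2
Reactants: 3 farnesyl PMB ether
Product: 5 terminal epoxide, via bromohydrin 4 (not isolated)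
Conditions: NBS (1.05 equiv), THF/H2O, 0 °C; then K2CO3, MeOH, 23 °C
Reagents that add atoms: water O; N-bromosuccinimide O=C1CCC(=O)N1Br (bromine of 4 only)
Why: van Tamelen terminal functionalisation, in which NBS in water-rich THF should attack the exposed terminal trisubstituted alkene to give the Markovnikov bromohydrin that base closes to the epoxide by intramolecular SN2 (the new stereocenter is racemic and is destroyed in step 3).

Step 3
Reactants: 5 terminal epoxide
Product: 7 C12 aldehyde, via diol 6 (not isolated)
Conditions: HIO4·2H2O, THF/Et2O, 0 °C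
Reagents that add atoms: water O (oxygen of diol 6 only, which leaves with acetone)
Why: periodic acid opens the epoxide to the glycol and cleaves it (Malaprade reaction), which should give the aldehyde whose carbonyl carbon becomes ring carbon C1.

Step 4
Reactants: 7 C12 aldehyde
Product: 8 1,1-dibromoalkene
Conditions: CBr4, PPh3, Zn dust, CH2Cl2, 23 °C (ylide pre-formed); then 7, 0 to 23 °C
Reagents that add atoms: tetrabromomethane BrC(Br)(Br)Br (as the ylide Ph3P=CBr2 made in the flask)
Why: Ramirez (Corey–Fuchs) dibromo-olefination, a Wittig-type reaction run under neutral conditions that the acid-sensitive polyene ether should tolerate.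

Step 5
Reactants: 8 1,1-dibromoalkene
Product: 9 (Z)-2-bromo-1,3-diene
Conditions: CH2=CHMgBr/ZnBr2 (1.2 equiv), PdCl2(DPEphos) (3 mol%; DPEphos = bis[2-(diphenylphosphino)phenyl] ether), THF, 0 to 23 °C
Reagents that add atoms: vinylmagnesium bromide C=C[Mg]Br (transmetallated in the flask to vinylzinc bromide)
Why: trans-selective Negishi mono-coupling of a 1,1-dibromoalkene, in which oxidative addition should occur at the less hindered C–Br bond trans to the alkyl chain, so that the vinyl group enters trans to the chain and fixes the diene geometry needed in step 8.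

Step 6
Reactants: 9 (Z)-2-bromo-1,3-diene
Product: 12 dienol, via dienyllithium 10 (not isolated), via lithium alkoxide 11 (not isolated)
Conditions: t-BuLi (2.1 equiv), Et2O, −78 °C; (CH2O)n, −78 to 0 °C; then H2O
Reagents that add atoms: tert-butyllithium [Li]C(C)(C)C (lithium of 10 and 11 only); formaldehyde C=O (as paraformaldehyde)
Why: bromine–lithium exchange of an alkenyl bromide proceeds with retention of alkene configuration and the alkenyllithium should add to formaldehyde, placing CH2OH cis to the chain.

Step 7
Reactants: 12 dienol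
Product: 13 dienyl methyl carbonate
Conditions: ClCO2Me, pyridine, CH2Cl2, 0 °C
Reagents that add atoms: methyl chloroformate COC(=O)Cl
Why: O-acylation to the carbonate, which serves as the leaving group for step 9 and whose inductive pull should switch off the directing effect of the C2 substituent of the diene in step 8.

Step 8
Reactants: 13 dienyl methyl carbonate; 14 methacrolein
Product: 15 (5S,6R)-cyclohexene carbaldehyde (Diels–Alder adduct)
Conditions: 14 (5 equiv), (S)-oxazaborolidine [(3aS)-1-(2-methylphenyl)-3,3-diphenyltetrahydro-1H,3H-pyrrolo[1,2-c][1,3,2]oxazaborole] (20 mol%), HNTf2 (18 mol%), CH2Cl2, −78 to −40 °C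
Reagents that add atoms: none
Why: The N-protonated oxazaborolidine binds the formyl oxygen of s-trans methacrolein and lowers its LUMO, and the diene then adds in a concerted but asynchronous Diels–Alder reaction in which the bond between the two unsubstituted CH2 termini (diene C4 and the β-carbon) is advanced and the bond between the substituted diene terminus and the α-carbon closes late. The closest known reaction type is the cationic oxazaborolidine-catalysed Diels–Alder reaction of 2-substituted acroleins with acyclic 1,3-dienes, which delivers α-quaternary cyclohexenecarbaldehydes with high enantioselectivity. The six-membered carbocycle is closed by an intermolecular suprafacial [4+2] cycloaddition that leaves the ring double bond between the two central diene carbons, exactly where step 9 needs it. The quaternary carbon should be set by catalyst-controlled attack on the Re face of C2 of the bound aldehyde, and the ring CH is set relative to it by the endo orientation of the boron-bound formyl group together with the (Z)-configured C2=C3 bond of 13 (chain "outside"), so that it becomes the (S)-stereocenter once the formyl group has been reduced to methyl. The "ortho" regiochemistry is secured by the alkyl chain on the diene terminus (largest HOMO coefficient at the free CH2 end) and by the carbonate oxygen, which disfavours the positive charge at diene C2 that the reversed orientation would require. The step also needs the conjugated diene to react in preference to the isolated trisubstituted alkenes, which its higher HOMO and the low temperature should ensure.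

Step 9
Reactants: 15 Diels–Alder adduct
Product: 16 exocyclic-methylene aldehyde
Conditions: Pd(OAc)2 (5 mol%), n-Bu3P (20 mol%), HCO2H, Et3N, THF, 40 °C
Reagents that add atoms: none
Why: Tsuji formate reduction of an allylic carbonate, in which the allylpalladium formate loses CO2 and should deliver hydride to the more substituted (ring) terminus to give the exocyclic alkene, with the stereocenters untouched.

Step 10
Reactants: 16 exocyclic-methylene aldehyde
Product: 18 PMB ether of the monocyclic diterpenol, via hydrazone 17 (not isolated)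
Conditions: N2H4·H2O, KOH, diethylene glycol, 130 °C then 200 °C, argon
Reagents that add atoms: hydrazine NN (nitrogen atoms of 17 only, lost as N2)
Why: Wolff–Kishner reduction (Huang–Minlon procedure) of a non-enolisable neopentyl aldehyde should give the second methyl group, making the quaternary carbon non-stereogenic and leaving the ring CH as the single (S)-stereocenter, while KOH in glycol is too weak a base to move the isolated alkenes.

Step 11
Reactants: 18 PMB ether
Product: 19 monocyclic diterpenol
Conditions: DDQ (1.2 equiv), CH2Cl2/pH 7 buffer, 0 °C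
Reagents that add atoms: none
Why: oxidative PMB cleavage, in which DDQ abstracts the benzylic hydride and water hydrolyses the oxocarbenium ion, which should free the allylic alcohol without touching the alkenes.

Step 12
Reactants: 19 monocyclic diterpenol; 20 Meldrum's acid
Product: 21 target malonic acid half ester
Conditions: 20 (1.1 equiv), toluene, 90 °C
Reagents that add atoms: none
Why: alcoholysis of Meldrum's acid with loss of acetone should give the mono-ester of malonic acid directly, below the temperature at which the half ester decarboxylates.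

**Compound list**
1 | (2E,6E)-farnesol | CC(C)=CCC/C(C)=C/CC/C(C)=C/CO | starting material
2 | sodium (2E,6E)-farnesolate | CC(C)=CCC/C(C)=C/CC/C(C)=C/C[O-].[Na+] | intermediate (not isolated)
3 | 1-methoxy-4-({[(2E,6E)-3,7,11-trimethyldodeca-2,6,10-trien-1-yl]oxy}methyl)benzene | CC(C)=CCC/C(C)=C/CC/C(C)=C/COCc1ccc(OC)cc1 | intermediate
4 | (6E,10E)-3-bromo-12-[(4-methoxyphenyl)methoxy]-2,6,10-trimethyldodeca-6,10-dien-2-ol (racemic) | CC(C)(O)C(Br)CC/C(C)=C/CC/C(C)=C/COCc1ccc(OC)cc1 | intermediate (not isolated)
5 | 3-[(3E,7E)-9-[(4-methoxyphenyl)methoxy]-3,7-dimethylnona-3,7-dien-1-yl]-2,2-dimethyloxirane (racemic) | CC1(C)OC1CC/C(C)=C/CC/C(C)=C/COCc1ccc(OC)cc1 | intermediate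
6 | (6E,10E)-12-[(4-methoxyphenyl)methoxy]-2,6,10-trimethyldodeca-6,10-diene-2,3-diol (racemic) | CC(C)(O)C(O)CC/C(C)=C/CC/C(C)=C/COCc1ccc(OC)cc1 | intermediate (not isolated)
7 | (4E,8E)-10-[(4-methoxyphenyl)methoxy]-4,8-dimethyldeca-4,8-dienal | O=CCC/C(C)=C/CC/C(C)=C/COCc1ccc(OC)cc1 | intermediate
8 | 1-({[(2E,6E)-11,11-dibromo-3,7-dimethylundeca-2,6,10-trien-1-yl]oxy}methyl)-4-methoxybenzene | BrC(Br)=CCC/C(C)=C/CC/C(C)=C/COCc1ccc(OC)cc1 | intermediate
9 | 1-({[(2E,6E,10Z)-11-bromo-3,7-dimethyltrideca-2,6,10,12-tetraen-1-yl]oxy}methyl)-4-methoxybenzene | C=C/C(Br)=C/CC/C(C)=C/CC/C(C)=C/COCc1ccc(OC)cc1 | intermediate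
10 | dienyllithium from 9 (lithium in place of bromine, vinyl trans to the chain) | C=C/C([Li])=C/CC/C(C)=C/CC/C(C)=C/COCc1ccc(OC)cc1 | intermediate (not isolated)
11 | lithium alkoxide of 12 | C=C/C(C[O-])=C/CC/C(C)=C/CC/C(C)=C/COCc1ccc(OC)cc1.[Li+] | intermediate (not isolated)
12 | (2Z,6E,10E)-2-ethenyl-12-[(4-methoxyphenyl)methoxy]-6,10-dimethyldodeca-2,6,10-trien-1-ol | C=C/C(CO)=C/CC/C(C)=C/CC/C(C)=C/COCc1ccc(OC)cc1 | intermediate
13 | (2Z,6E,10E)-2-ethenyl-12-[(4-methoxyphenyl)methoxy]-6,10-dimethyldodeca-2,6,10-trien-1-yl methyl carbonate | C=C/C(COC(=O)OC)=C/CC/C(C)=C/CC/C(C)=C/COCc1ccc(OC)cc1 | intermediate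
14 | methacrolein (2-methylprop-2-enal) | CC(=C)C=O | starting material
15 | {(5S,6R)-5-formyl-6-[(3E,7E)-9-[(4-methoxyphenyl)methoxy]-3,7-dimethylnona-3,7-dien-1-yl]-5-methylcyclohex-1-en-1-yl}methyl methyl carbonate (formyl cis to the chain) | COC(=O)OCC1=CCC[C@](C)(C=O)[C@@H]1CC/C(C)=C/CC/C(C)=C/COCc1ccc(OC)cc1 | intermediate
16 | (1S,2R)-2-[(3E,7E)-9-[(4-methoxyphenyl)methoxy]-3,7-dimethylnona-3,7-dien-1-yl]-1-methyl-3-methylidenecyclohexane-1-carbaldehyde | C=C1CCC[C@](C)(C=O)[C@@H]1CC/C(C)=C/CC/C(C)=C/COCc1ccc(OC)cc1 | intermediate
17 | (E)-hydrazone of 16, (1S,2R) | C=C1CCC[C@](C)(/C=N/N)[C@@H]1CC/C(C)=C/CC/C(C)=C/COCc1ccc(OC)cc1 | intermediate (not isolated)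
18 | 1-({[(2E,6E)-9-[(1S)-2,2-dimethyl-6-methylidenecyclohexyl]-3,7-dimethylnona-2,6-dien-1-yl]oxy}methyl)-4-methoxybenzene | C=C1CCCC(C)(C)[C@@H]1CC/C(C)=C/CC/C(C)=C/COCc1ccc(OC)cc1 | intermediate
19 | (2E,6E)-9-[(1S)-2,2-dimethyl-6-methylidenecyclohexyl]-3,7-dimethylnona-2,6-dien-1-ol | C=C1CCCC(C)(C)[C@@H]1CC/C(C)=C/CC/C(C)=C/CO | intermediate
20 | Meldrum's acid (2,2-dimethyl-1,3-dioxane-4,6-dione) | CC1(C)OC(=O)CC(=O)O1 | starting material
21 | 3-{[(2E,6E)-9-[(1S)-2,2-dimethyl-6-methylidenecyclohexyl]-3,7-dimethylnona-2,6-dien-1-yl]oxy}-3-oxopropanoic acid | C=C1CCCC(C)(C)[C@@H]1CC/C(C)=C/CC/C(C)=C/COC(=O)CC(=O)O | target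

**Step count and risks**
Total step count: 12. Longest linear sequence: 12 steps (1 to 21).

Steps most likely to fail:

1. Step 8. What may go wrong: loss of the endo preference or of facial discrimination, either of which lowers the enantiomeric purity of the ring stereocenter once step 10 has made the quaternary carbon non-stereogenic; reversed orientation of the addends; or acid-triggered cyclisation of the polyene chain. The endo and exo adducts are diastereomers and can be separated at the stage of 15. Fallback (resolution instead of catalyst control): it sets out from 13, which is combined with 14 under an achiral Lewis acid (EtAlCl2, CH2Cl2, −78 °C) to give the racemic endo adduct F1. Condensation of F1 with (1R,2R)-N,N'-dimethyl-1,2-diphenylethane-1,2-diamine (molecular sieves, Et2O) should give the two diastereomeric aminals, the aminal of the (5S,6R)-aldehyde F2 and the aminal of its mirror-image aldehyde F3. These are separated by chromatography, and mild aqueous acid hydrolysis of F2 returns enantiopure 15, where the route is rejoined.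

2. Step 10. What may go wrong: incomplete decomposition of the hindered hydrazone, azine formation, or heat- and base-driven migration of the exocyclic double bond. Fallback (stepwise deoxygenation by hydride displacement): it sets out from 16, which is reduced with NaBH4 (MeOH, 0 °C) to the neopentyl alcohol F4. F4 is converted with MsCl/Et3N into the mesylate F5, and F5 is reduced with LiBHEt3 (THF, reflux) to 18, where the route is rejoined.

3. Step 9. What may go wrong: hydride transfer to the exocyclic allyl terminus, giving the endocyclic 2-methylcyclohexene isomer, or β-hydride elimination from the allylpalladium intermediate to a diene. Fallback (sigmatropic transposition instead of allylpalladium chemistry): it sets out from 15, which is submitted first to the Huang–Minlon conditions of step 10. These also saponify the carbonate, so the reduction runs through the hydroxy hydrazone F6 to the gem-dimethyl allylic alcohol F7. A Myers reductive transposition of F7 (2-nitrobenzenesulfonylhydrazide, PPh3, diethyl azodicarboxylate, THF, −30 to 23 °C) should give the Mitsunobu product F8, which loses 2-nitrobenzenesulfinic acid to the allylic diazene F9. Retro-ene loss of N2 from F9 moves the double bond to the exocyclic position and gives 18, where the route is rejoined (16 and 17 are bypassed).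

**Further compounds**
F1 | step 8 | racemic 15 (1:1 mixture of 15 and its mirror image) | COC(=O)OCC1=CCC[C@](C)(C=O)[C@@H]1CC/C(C)=C/CC/C(C)=C/COCc1ccc(OC)cc1.COC(=O)OCC1=CCC[C@@](C)(C=O)[C@H]1CC/C(C)=C/CC/C(C)=C/COCc1ccc(OC)cc1
F2 | step 8 | {(5S,6S)-5-[(4R,5R)-1,3-dimethyl-4,5-diphenylimidazolidin-2-yl]-6-[(3E,7E)-9-[(4-methoxyphenyl)methoxy]-3,7-dimethylnona-3,7-dien-1-yl]-5-methylcyclohex-1-en-1-yl}methyl methyl carbonate (aminal of 15) | COC(=O)OCC1=CCC[C@](C)(C2N(C)[C@H](c3ccccc3)[C@@H](c3ccccc3)N2C)[C@@H]1CC/C(C)=C/CC/C(C)=C/COCc1ccc(OC)cc1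
F3 | step 8 | (5R,6R)-diastereomer of F2 with the same (4R,5R)-imidazolidine (aminal of the mirror image of 15) | COC(=O)OCC1=CCC[C@@](C)(C2N(C)[C@H](c3ccccc3)[C@@H](c3ccccc3)N2C)[C@H]1CC/C(C)=C/CC/C(C)=C/COCc1ccc(OC)cc1
F4 | step 10 | [(1S,2R)-2-[(3E,7E)-9-[(4-methoxyphenyl)methoxy]-3,7-dimethylnona-3,7-dien-1-yl]-1-methyl-3-methylidenecyclohexyl]methanol | C=C1CCC[C@](C)(CO)[C@@H]1CC/C(C)=C/CC/C(C)=C/COCc1ccc(OC)cc1
F5 | step 10 | [(1S,2R)-2-[(3E,7E)-9-[(4-methoxyphenyl)methoxy]-3,7-dimethylnona-3,7-dien-1-yl]-1-methyl-3-methylidenecyclohexyl]methyl methanesulfonate | C=C1CCC[C@](C)(COS(C)(=O)=O)[C@@H]1CC/C(C)=C/CC/C(C)=C/COCc1ccc(OC)cc1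
F6 | step 9 | {(5S,6S)-5-[(E)-hydrazinylidenemethyl]-6-[(3E,7E)-9-[(4-methoxyphenyl)methoxy]-3,7-dimethylnona-3,7-dien-1-yl]-5-methylcyclohex-1-en-1-yl}methanol | OCC1=CCC[C@](C)(/C=N/N)[C@@H]1CC/C(C)=C/CC/C(C)=C/COCc1ccc(OC)cc1
F7 | step 9 | {(6S)-6-[(3E,7E)-9-[(4-methoxyphenyl)methoxy]-3,7-dimethylnona-3,7-dien-1-yl]-5,5-dimethylcyclohex-1-en-1-yl}methanol | OCC1=CCCC(C)(C)[C@@H]1CC/C(C)=C/CC/C(C)=C/COCc1ccc(OC)cc1
F8 | step 9 | N-({(6S)-6-[(3E,7E)-9-[(4-methoxyphenyl)methoxy]-3,7-dimethylnona-3,7-dien-1-yl]-5,5-dimethylcyclohex-1-en-1-yl}methyl)-2-nitrobenzenesulfonohydrazide | NN(CC1=CCCC(C)(C)[C@@H]1CC/C(C)=C/CC/C(C)=C/COCc1ccc(OC)cc1)S(=O)(=O)c1ccccc1[N+](=O)[O-]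
F9 | step 9 | ({(6S)-6-[(3E,7E)-9-[(4-methoxyphenyl)methoxy]-3,7-dimethylnona-3,7-dien-1-yl]-5,5-dimethylcyclohex-1-en-1-yl}methyl)diazene | N=NCC1=CCCC(C)(C)[C@@H]1CC/C(C)=C/CC/C(C)=C/COCc1ccc(OC)cc1
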